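**Plan**

- Unprimed locants are flavone numbering, primed locants are dihydrobenzofuran numbering. After removal of a silyl group from O3', ring C is cut at C4a–C4, C4–C3 and O1–C2 into 2-iodophloroglucinol triacetate (ring A), CO (C4) and a ring B aryl acetylene (C2, C3).
- The enabling feature is ring C (O1, C2, C3, C4, C4a, C8a): a pyran-4-one whose carbonyl carbon C4 lies between ring A carbon C4a and the C3=C2 unit bearing ring B, with O1 on C8a ortho to C4a. Ring A carries the same oxygen on both carbons next to C4a, so the iodide is symmetric.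
- The alkyne is cut at C5'–C(sp) (Sonogashira), at the two C–CH3 bonds of the carbinol (Grignard), at O1'–C2' (phenoxide SN2) and at C2'–C3' (aldol), leading back to 4-iodophenol, prenyl bromide and a chloroacetyl oxazolidinone.
- Forward: 4-iodophenol is prenylated and formylated, the aldol joins the two-carbon unit, the dihydrofuran ring closes, the carbinol and alkyne are installed, ring C is closed on the preformed ring A iodide, and the silyl ether is removed last.
- Stereochemistry: C3' comes from an Evans syn aldol with the (S)-4-benzyl auxiliary, giving the (2S,3R) chlorohydrin. C2' comes from SN2 inversion of the chloride, giving the trans (2R,3R) ring.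

Key step: step 12

Remark: in the target SMILES both stereocentres are R and the C3' hydroxyl is trans to the C2' hydroxypropyl group; reagent 6 is taken as purchasable (otherwise one N-acylation of (S)-4-benzyloxazolidin-2-one with chloroacetyl chloride).

**Route**

Step 1
Reactants: 1 4-iodophenol; 2 prenyl bromide (1-bromo-3-methylbut-2-ene)
Product: 3 4-iodo-2-(3-methylbut-2-en-1-yl)phenol
Conditions: NaH, toluene, 0 °C; then 2, rt
Reagents that add atoms: none
Why: Ortho-C-alkylation of a phenoxide, in which the sodium phenoxide reacts in toluene as a tight ion pair at the ortho carbon (the para position is blocked by iodine) and rearomatises to the 2-prenylphenol.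

Step 2
Reactants: 3 4-iodo-2-(3-methylbut-2-en-1-yl)phenol
Product: 4 2-hydroxy-5-iodo-3-(3-methylbut-2-en-1-yl)benzaldehyde
Conditions: MgCl2, Et3N, (CH2O)n, MeCN, reflux; then cold dilute HCl
Reagents that add atoms: paraformaldehyde (reacts as formaldehyde), C=O
Why: Casnati–Skattebøl ortho-formylation, in which the magnesium phenoxide delivers formaldehyde to the only free ortho position and a second formaldehyde oxidises the benzylic alkoxide by hydride transfer, conditions that leave the prenyl group and the aryl iodide alone.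

Step 3
Reactants: 4 2-hydroxy-5-iodo-3-(3-methylbut-2-en-1-yl)benzaldehyde
Product: 5 2-(tert-butyldimethylsilyloxy)-5-iodo-3-(3-methylbut-2-en-1-yl)benzaldehyde
Conditions: TBSCl, imidazole, DMAP (cat.), DMF, rt
Reagents that add atoms: tert-butyldimethylsilyl chloride, CC(C)(C)[Si](C)(C)Cl
Why: Routine O-silylation of a phenol, which removes the acidic proton that would consume the boron reagent of the aldol and gives a group that fluoride later removes selectively.

Step 4
Reactants: 5 2-(tert-butyldimethylsilyloxy)-5-iodo-3-(3-methylbut-2-en-1-yl)benzaldehyde; 6 (S)-4-benzyl-3-(chloroacetyl)oxazolidin-2-one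
Product: 9 (S)-4-benzyl-3-{(2S,3R)-3-[2-(tert-butyldimethylsilyloxy)-5-iodo-3-(3-methylbut-2-en-1-yl)phenyl]-2-chloro-3-hydroxypropanoyl}oxazolidin-2-one, via Z-dibutylboron enolate 7 (not isolated), via dibutylboron aldolate 8 (not isolated)
Conditions: 6, Bu2BOTf, Et3N, CH2Cl2, −78 °C; 5, −78 → 0 °C; then pH 7 buffer, MeOH, H2O2, 0 °C
Reagents that add atoms: none
Why: Evans syn aldol reaction, in which the Z boron enolate reacts through a chair Zimmerman–Traxler transition state with the auxiliary carbonyl turned away from the enolate oxygen and the benzyl group shielding one face, so the (2S,3R) syn chlorohydrin should form, fixing C3' of the target and placing the chloride for later inversion.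

Step 5
Reactants: 9 the syn aldol adduct
Product: 10 (S)-4-benzyl-3-{(2S,3R)-3-(tert-butyldimethylsilyloxy)-3-[2-(tert-butyldimethylsilyloxy)-5-iodo-3-(3-methylbut-2-en-1-yl)phenyl]-2-chloropropanoyl}oxazolidin-2-one
Conditions: TBSOTf, 2,6-lutidine, CH2Cl2, −78 → 0 °C
Reagents that add atoms: tert-butyldimethylsilyl triflate, CC(C)(C)[Si](C)(C)OS(=O)(=O)C(F)(F)F
Why: Silylation of a hindered secondary alcohol with the silyl triflate, which blocks epoxide formation and retro-aldol cleavage in the basic steps that follow and installs the O3' protecting group carried to the end.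

Step 6
Reactants: 10 the bis-silyl chloro imide
Product: 12 (S)-4-benzyl-3-{[(2R,3R)-3-(tert-butyldimethylsilyloxy)-5-iodo-7-(3-methylbut-2-en-1-yl)-2,3-dihydrobenzofuran-2-yl]carbonyl}oxazolidin-2-one, via cesium phenoxide 11 (not isolated)
Conditions: CsF, DMF, 0 °C → rt
Reagents that add atoms: none
Why: Fluoride-induced desilylative intramolecular Williamson etherification, in which the aryl silyl ether is cleaved much faster than the alkyl silyl ether and the cesium phenoxide displaces the activated α-chloride by 5-exo-tet SN2 with inversion, converting the (2S) chloride into the (2R) ether trans to the C3' silyloxy group.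

Step 7
Reactants: 12 the trans dihydrobenzofuran imide
Product: 13 methyl (2R,3R)-3-(tert-butyldimethylsilyloxy)-5-iodo-7-(3-methylbut-2-en-1-yl)-2,3-dihydrobenzofuran-2-carboxylate
Conditions: MeOMgBr (from MeMgBr and MeOH), CH2Cl2–MeOH, 0 °C; aq NH4Cl
Reagents that add atoms: methanol (delivered as bromomagnesium methoxide), CO
Why: Transesterification of an N-acyloxazolidinone with bromomagnesium methoxide at the exocyclic carbonyl, which the α-aryloxy group activates, releasing the auxiliary while the trans arrangement, being the more stable one, is not endangered by the mild base.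

Step 8
Reactants: 13 the methyl ester
Product: 14 2-[(2R,3R)-3-(tert-butyldimethylsilyloxy)-5-iodo-7-(3-methylbut-2-en-1-yl)-2,3-dihydrobenzofuran-2-yl]propan-2-ol
Conditions: MeMgBr (3.5 equiv), THF, −20 → 0 °C; aq NH4Cl
Reagents that add atoms: methylmagnesium bromide, C[Mg]Br
Why: Double Grignard addition to an ester through the methyl ketone, fast for an α-alkoxy ester at low temperature, so that enolisation at C2' and iodine–magnesium exchange should not compete.

Step 9
Reactants: 14 the iodo carbinol; 15 trimethylsilylacetylene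
Product: 17 2-[(2R,3R)-3-(tert-butyldimethylsilyloxy)-5-ethynyl-7-(3-methylbut-2-en-1-yl)-2,3-dihydrobenzofuran-2-yl]propan-2-ol, via trimethylsilyl alkyne 16 (not isolated)
Conditions: PdCl2(PPh3)2 (3 mol %), CuI (5 mol %), Et3N, THF, rt; then K2CO3, MeOH, rt
Reagents that add atoms: none
Why: Sonogashira coupling of an aryl iodide at room temperature followed by methanolysis of the alkynyl C–Si bond, conditions under which the secondary silyl ether, the tertiary alcohol and the prenyl group are stable.

Step 10
Reactants: 18 phloroglucinol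
Product: 19 2-iodobenzene-1,3,5-triol
Conditions: I2 (1.0 equiv), NaHCO3, THF–H2O, 0 °C; used at once
Reagents that add atoms: iodine, II
Why: Electrophilic aromatic iodination of a highly activated arene whose three free positions are equivalent, so one equivalent of iodine at low temperature should give a single mono-iodide.

Step 11
Reactants: 19 2-iodobenzene-1,3,5-triol
Product: 20 2-iodobenzene-1,3,5-triyl triacetate
Conditions: Ac2O, pyridine, DMAP (cat.), CH2Cl2, 0 °C → rt
Reagents that add atoms: acetic anhydride, CC(=O)OC(C)=O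
Why: Exhaustive O-acetylation of phenols, which stabilises the iodide against loss of iodine and supplies the ortho acetoxy group that the annulation needs.

Step 12
Reactants: 17 the ring B alkyne; 20 2-iodobenzene-1,3,5-triyl triacetate; 21 carbon monoxide
Product: 24 2-[(2R,3R)-3-(tert-butyldimethylsilyloxy)-2-(2-hydroxypropan-2-yl)-7-(3-methylbut-2-en-1-yl)-2,3-dihydrobenzofuran-5-yl]-5,7-dihydroxy-4H-chromen-4-one, via triacetoxy ynone 22 (not isolated), via enaminone 23 (not isolated)
Conditions: PdCl2(PPh3)2 (5 mol %), dppp (5 mol %), thiourea (5 mol %), Et2NH (excess), DMF, CO (1 atm), 40 °C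
Reagents that add atoms: none
Why: Zerovalent palladium generated from PdCl2(PPh3)2 adds to the C–I bond of 20, CO inserts to give an aroylpalladium species, and copper-free, amine-assisted transfer of the acetylide of 17 followed by reductive elimination forms C4a–C4 and C4–C3 in ynone 22. Diethylamine then adds to the ynone and cleaves the aryl acetates by aminolysis to give enaminone 23, whose ortho phenoxide attacks C2 in a 6-endo-trig addition–elimination that forms O1–C2 and releases the amine. The closest known reaction is the palladium-catalysed carbonylative annulation of ortho-iodophenyl acetates with terminal arylacetylenes to flavones, a carbonylative Sonogashira coupling with cyclisation in the same flask. No stereocentre is created, and the two centres of 17 are remote from the reacting alkyne and stable to mild base at 40 °C. Carbonylation must outrun direct alkynylation, which the CO atmosphere, the absence of copper and the acetate masking of the phenol should secure, and 6-endo closure must outrun 5-exo closure to an aurone, which the enaminone enforces because C2 is its only electrophilic carbon. Both carbons flanking the iodide in 20 carry the same acetoxy group, so either phenol closes the same ring C and no regiochemical question arises.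

Step 13
Reactants: 24 the 3'-O-silyl flavone
Product: 25 5,7-dihydroxy-2-[(2R,3R)-3-hydroxy-2-(2-hydroxypropan-2-yl)-7-(3-methylbut-2-en-1-yl)-2,3-dihydrobenzofuran-5-yl]-4H-chromen-4-one
Conditions: Bu4NF, AcOH, THF, 0 °C → rt
Reagents that add atoms: none
Why: Fluoride-mediated cleavage of a silyl ether under buffered, non-acidic conditions, which avoids dehydration of the benzylic carbinol to a benzofuran and leaves both stereocentres, the prenyl group and the flavone untouched.

**Compound list**

1 | 4-iodophenol | Oc1ccc(I)cc1 | starting material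
2 | prenyl bromide (1-bromo-3-methylbut-2-ene) | CC(C)=CCBr | starting material
3 | 4-iodo-2-(3-methylbut-2-en-1-yl)phenol | CC(C)=CCc1cc(I)ccc1O | intermediate
4 | 2-hydroxy-5-iodo-3-(3-methylbut-2-en-1-yl)benzaldehyde | CC(C)=CCc1cc(I)cc(C=O)c1O | intermediate
5 | 2-(tert-butyldimethylsilyloxy)-5-iodo-3-(3-methylbut-2-en-1-yl)benzaldehyde | CC(C)=CCc1cc(I)cc(C=O)c1O[Si](C)(C)C(C)(C)C | intermediate
6 | (S)-4-benzyl-3-(chloroacetyl)oxazolidin-2-one | O=C(CCl)N1[C@@H](Cc2ccccc2)COC1=O | starting material
7 | Z-dibutylboron enolate of 6 (not isolated) | Cl/C=C(\OB(CCCC)CCCC)N1[C@@H](Cc2ccccc2)COC1=O | intermediate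
8 | dibutylboron aldolate of 9 (not isolated) | O=C([C@@H](Cl)[C@H](OB(CCCC)CCCC)c1cc(I)cc(CC=C(C)C)c1O[Si](C)(C)C(C)(C)C)N1[C@@H](Cc2ccccc2)COC1=O | intermediate
9 | (S)-4-benzyl-3-{(2S,3R)-3-[2-(tert-butyldimethylsilyloxy)-5-iodo-3-(3-methylbut-2-en-1-yl)phenyl]-2-chloro-3-hydroxypropanoyl}oxazolidin-2-one | O=C([C@@H](Cl)[C@H](O)c1cc(I)cc(CC=C(C)C)c1O[Si](C)(C)C(C)(C)C)N1[C@@H](Cc2ccccc2)COC1=O | intermediate
10 | (S)-4-benzyl-3-{(2S,3R)-3-(tert-butyldimethylsilyloxy)-3-[2-(tert-butyldimethylsilyloxy)-5-iodo-3-(3-methylbut-2-en-1-yl)phenyl]-2-chloropropanoyl}oxazolidin-2-one | O=C([C@@H](Cl)[C@H](O[Si](C)(C)C(C)(C)C)c1cc(I)cc(CC=C(C)C)c1O[Si](C)(C)C(C)(C)C)N1[C@@H](Cc2ccccc2)COC1=O | intermediate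
11 | cesium phenoxide of desilylated 10 (not isolated) | O=C([C@@H](Cl)[C@H](O[Si](C)(C)C(C)(C)C)c1cc(I)cc(CC=C(C)C)c1[O-])N1[C@@H](Cc2ccccc2)COC1=O.[Cs+] | intermediate
12 | (S)-4-benzyl-3-{[(2R,3R)-3-(tert-butyldimethylsilyloxy)-5-iodo-7-(3-methylbut-2-en-1-yl)-2,3-dihydrobenzofuran-2-yl]carbonyl}oxazolidin-2-one (trans) | CC(C)=CCc1cc(I)cc2c1O[C@@H](C(=O)N3[C@@H](Cc4ccccc4)COC3=O)[C@@H]2O[Si](C)(C)C(C)(C)C | intermediate
13 | methyl (2R,3R)-3-(tert-butyldimethylsilyloxy)-5-iodo-7-(3-methylbut-2-en-1-yl)-2,3-dihydrobenzofuran-2-carboxylate | CC(C)=CCc1cc(I)cc2c1O[C@@H](C(=O)OC)[C@@H]2O[Si](C)(C)C(C)(C)C | intermediate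
14 | 2-[(2R,3R)-3-(tert-butyldimethylsilyloxy)-5-iodo-7-(3-methylbut-2-en-1-yl)-2,3-dihydrobenzofuran-2-yl]propan-2-ol | CC(C)=CCc1cc(I)cc2c1O[C@@H](C(C)(C)O)[C@@H]2O[Si](C)(C)C(C)(C)C | intermediate
15 | trimethylsilylacetylene | C#C[Si](C)(C)C | starting material
16 | 2-[(2R,3R)-3-(tert-butyldimethylsilyloxy)-7-(3-methylbut-2-en-1-yl)-5-[(trimethylsilyl)ethynyl]-2,3-dihydrobenzofuran-2-yl]propan-2-ol (not isolated) | CC(C)=CCc1cc(C#C[Si](C)(C)C)cc2c1O[C@@H](C(C)(C)O)[C@@H]2O[Si](C)(C)C(C)(C)C | intermediate
17 | 2-[(2R,3R)-3-(tert-butyldimethylsilyloxy)-5-ethynyl-7-(3-methylbut-2-en-1-yl)-2,3-dihydrobenzofuran-2-yl]propan-2-ol | CC(C)=CCc1cc(C#C)cc2c1O[C@@H](C(C)(C)O)[C@@H]2O[Si](C)(C)C(C)(C)C | intermediate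
18 | phloroglucinol | Oc1cc(O)cc(O)c1 | starting material
19 | 2-iodobenzene-1,3,5-triol | Oc1cc(O)c(I)c(O)c1 | intermediate
20 | 2-iodobenzene-1,3,5-triyl triacetate | CC(=O)Oc1cc(OC(C)=O)c(I)c(OC(C)=O)c1 | intermediate
21 | carbon monoxide | [C-]#[O+] | starting material
22 | 2-{3-[(2R,3R)-3-(tert-butyldimethylsilyloxy)-2-(2-hydroxypropan-2-yl)-7-(3-methylbut-2-en-1-yl)-2,3-dihydrobenzofuran-5-yl]prop-2-ynoyl}benzene-1,3,5-triyl triacetate (not isolated) | CC(C)=CCc1cc(C#CC(=O)c3c(OC(C)=O)cc(OC(C)=O)cc3OC(C)=O)cc2c1O[C@@H](C(C)(C)O)[C@@H]2O[Si](C)(C)C(C)(C)C | intermediate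
23 | 3-(diethylamino)-3-[(2R,3R)-3-(tert-butyldimethylsilyloxy)-2-(2-hydroxypropan-2-yl)-7-(3-methylbut-2-en-1-yl)-2,3-dihydrobenzofuran-5-yl]-1-(2,4,6-trihydroxyphenyl)prop-2-en-1-one (not isolated) | CC(C)=CCc1cc(C(=CC(=O)c3c(O)cc(O)cc3O)N(CC)CC)cc2c1O[C@@H](C(C)(C)O)[C@@H]2O[Si](C)(C)C(C)(C)C | intermediate
24 | 2-[(2R,3R)-3-(tert-butyldimethylsilyloxy)-2-(2-hydroxypropan-2-yl)-7-(3-methylbut-2-en-1-yl)-2,3-dihydrobenzofuran-5-yl]-5,7-dihydroxy-4H-chromen-4-one | CC(C)=CCc1cc(-c2cc(=O)c3c(O)cc(O)cc3o2)cc2c1O[C@@H](C(C)(C)O)[C@@H]2O[Si](C)(C)C(C)(C)C | intermediate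
25 | 5,7-dihydroxy-2-[(2R,3R)-3-hydroxy-2-(2-hydroxypropan-2-yl)-7-(3-methylbut-2-en-1-yl)-2,3-dihydrobenzofuran-5-yl]-4H-chromen-4-one (CNP0172554.2) | CC(C)=CCc1cc(-c2cc(=O)c3c(O)cc(O)cc3o2)cc2c1O[C@@H](C(C)(C)O)[C@@H]2O | target

**Count and risks**

Total step count: 13 (steps 1–9 to alkyne 17, steps 10–11 to iodide 20, step 12, step 13).
Longest linear sequence: 11 steps (1 → 3 → 4 → 5 → 9 → 10 → 12 → 13 → 14 → 17 → 24 → 25).

Steps most likely to fail:

Step 12. Aminolysis of the acetates may run ahead of the coupling and leave an electron-rich iodophenoxide that adds to palladium slowly and loses iodine by protonation. Diethylamine may also capture the aroylpalladium intermediate as an amide, or the alkyne may couple without taking up CO. The fallback sets out from 17, returns at 24 and builds ring C without palladium. Alkyne 17 is deprotonated twice with n-BuLi (THF, −78 °C) and added to 2,4,6-tris(tert-butyldimethylsilyloxy)benzaldehyde F1 (from commercial 2,4,6-trihydroxybenzaldehyde, TBSCl and imidazole) to give the propargylic alcohol F2 as a mixture of carbinol epimers. MnO2 in CH2Cl2 oxidises it to the ynone F3, and Et2NH in EtOH adds to give the silylated enaminone F4. K2CO3 in MeOH then cleaves only the three aryl silyl ethers, so that enaminone 23 forms and closes by the same 6-endo addition–elimination to 24.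

Step 6. The freed phenoxide may attack the imide carbonyl and lactonise with loss of the auxiliary. The chloride-bearing carbon may epimerise before ring closure, or base may expel silanolate from the product and aromatise it to a benzofuran. The fallback sets out from 10, returns at 13 and closes the ring on an ester, which the phenoxide cannot acylate productively and which is less acidic. MeOMgBr in CH2Cl2–MeOH at 0 °C exchanges the auxiliary first, giving methyl (2S,3R)-3-(tert-butyldimethylsilyloxy)-3-[2-(tert-butyldimethylsilyloxy)-5-iodo-3-(3-methylbut-2-en-1-yl)phenyl]-2-chloropropanoate F5. CsF in DMF then removes the aryl silyl group and the phenoxide displaces the chloride with inversion to give 13 directly.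

Step 1. The ambident phenoxide may alkylate on oxygen or twice on carbon instead of once at the ortho carbon. The fallback sets out from 1, returns at 3 and installs the side chain through a sigmatropic shift. Allyl bromide and K2CO3 in acetone give allyl 4-iodophenyl ether F6, and an aromatic Claisen rearrangement in N,N-diethylaniline at about 200 °C gives 2-allyl-4-iodophenol F7. Cross-metathesis with 2-methyl-2-butene (second-generation Grubbs catalyst RuCl2(=CHPh)(H2IMes)(PCy3), CH2Cl2, 40 °C) converts the allyl group into the prenyl group of 3.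

Further compounds
F1 | step 12 | 2,4,6-tris(tert-butyldimethylsilyloxy)benzaldehyde | O=Cc1c(O[Si](C)(C)C(C)(C)C)cc(O[Si](C)(C)C(C)(C)C)cc1O[Si](C)(C)C(C)(C)C
F2 | step 12 | 3-[(2R,3R)-3-(tert-butyldimethylsilyloxy)-2-(2-hydroxypropan-2-yl)-7-(3-methylbut-2-en-1-yl)-2,3-dihydrobenzofuran-5-yl]-1-[2,4,6-tris(tert-butyldimethylsilyloxy)phenyl]prop-2-yn-1-ol (carbinol epimers) | CC(C)=CCc1cc(C#CC(O)c3c(O[Si](C)(C)C(C)(C)C)cc(O[Si](C)(C)C(C)(C)C)cc3O[Si](C)(C)C(C)(C)C)cc2c1O[C@@H](C(C)(C)O)[C@@H]2O[Si](C)(C)C(C)(C)C
F3 | step 12 | 3-[(2R,3R)-3-(tert-butyldimethylsilyloxy)-2-(2-hydroxypropan-2-yl)-7-(3-methylbut-2-en-1-yl)-2,3-dihydrobenzofuran-5-yl]-1-[2,4,6-tris(tert-butyldimethylsilyloxy)phenyl]prop-2-yn-1-one | CC(C)=CCc1cc(C#CC(=O)c3c(O[Si](C)(C)C(C)(C)C)cc(O[Si](C)(C)C(C)(C)C)cc3O[Si](C)(C)C(C)(C)C)cc2c1O[C@@H](C(C)(C)O)[C@@H]2O[Si](C)(C)C(C)(C)C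
F4 | step 12 | 3-(diethylamino)-3-[(2R,3R)-3-(tert-butyldimethylsilyloxy)-2-(2-hydroxypropan-2-yl)-7-(3-methylbut-2-en-1-yl)-2,3-dihydrobenzofuran-5-yl]-1-[2,4,6-tris(tert-butyldimethylsilyloxy)phenyl]prop-2-en-1-one | CC(C)=CCc1cc(C(=CC(=O)c3c(O[Si](C)(C)C(C)(C)C)cc(O[Si](C)(C)C(C)(C)C)cc3O[Si](C)(C)C(C)(C)C)N(CC)CC)cc2c1O[C@@H](C(C)(C)O)[C@@H]2O[Si](C)(C)C(C)(C)C
F5 | step 6 | methyl (2S,3R)-3-(tert-butyldimethylsilyloxy)-3-[2-(tert-butyldimethylsilyloxy)-5-iodo-3-(3-methylbut-2-en-1-yl)phenyl]-2-chloropropanoate | COC(=O)[C@@H](Cl)[C@H](O[Si](C)(C)C(C)(C)C)c1cc(I)cc(CC=C(C)C)c1O[Si](C)(C)C(C)(C)C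
F6 | step 1 | allyl 4-iodophenyl ether | C=CCOc1ccc(I)cc1
F7 | step 1 | 2-allyl-4-iodophenol | C=CCc1cc(I)ccc1O
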